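The data were computed with constants of no real substance; scatter was added.

At 10 h the ash run lies well past the last elm reading at 3.4 h. You asked for a quick number, with the hunch that little happens in between, so I began by testing that hunch on elm.

| flask | starting material | partner | time |
|---|---|---|---|
| elm | 50.0 mM | 100 mM |  |
| maple | 30.0 mM | 80.0 mM |  |
| alder | 50.0 mM | 300 mM |  |
| oak | 150 mM | 100 mM |  |
| ash | 50.0 mM | 100 mM | 10 h |

| run | time / h | [product] / mM |
|---|---|---|
| elm run | 0.19 | 1.4 |
| elm run | 0.59 | 5.7 |
| elm run | 1.1 | 9.5 |
| elm run | 1.8 | 12.8 |
| elm run | 2.5 | 13.8 |
| elm run | 3.4 | 14.2 |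
| maple run | 0.19 | 0.2 |
| maple run | 0.59 | 3.0 |
| maple run | 1.1 | 5.3 |
| maple run | 1.8 | 6.9 |
| maple run | 2.5 | 7.7 |
| maple run | 3.4 | 7.3 |
| alder run | 0.19 | 4.0 |
| alder run | 0.59 | 12.4 |
| alder run | 1.1 | 18.5 |
| alder run | 1.8 | 20.4 |
| alder run | 2.5 | 21.6 |
| alder run | 3.4 | 20.7 |
| oak run | 0.19 | 4.3 |
| oak run | 0.59 | 17.1 |
| oak run | 1.1 | 27.9 |
| oak run | 1.8 | 34.5 |
| oak run | 2.5 | 36.1 |
| oak run | 3.4 | 37.7 |

(each reading ± 0.4 mM)

- Overall: starting material + partner -> product.
- Constant volume, constant temperature.
- "The second partner" is partner.
- An order is taken over about fifteen percent of the charge, up and down.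

- order of the initial rate in [partner], near the charge of the elm run, the rate being that where two percent of its starting material are product
- order of the initial rate in [starting material], near the charge of the elm run, the rate being that where two percent of its starting material are product (one fixed amount of product, the same in the runs compared)
- product in the ash run at 10 h, as a share of the starting material charged

Ash has elm's charge, so I read it from elm. Elm holds more partner than starting material, which makes the starting material the limiting reagent, so I took complete conversion as the zero of my scale. Elm's last reading over its charge was 28.4%, and I carried this end share, called φ, with its gap to complete conversion, 71.6%. Elm's last two readings differed by 0.400 mM, one standard deviation of a reading, so I committed to φ for ash.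

The forecast gave 0.8 for partner, 0.95 for starting material and 29% for ash, noting “Either way, ash has elm's charge”. I made no order of my own, and on ash its share stood close to my φ.

The simulation gave 0.64 for partner, 0.70 for starting material and 28.9% for ash.

    starting material ⇌ intermediate (1.966 h⁻¹, 1.195 h⁻¹)
    intermediate + partner → product (11.74 L mol⁻¹ h⁻¹)
    partner → lost reagent (0.2934 h⁻¹)
    starting material → decomposed substrate (1.883 h⁻¹)

The gap in ash comes mainly from the loss of starting material to decomposed substrate: the same run with that step taken away reached 71.9%, against 28.9% as it stands. That rise covers 60.1% of the gap read from elm. On oak, with 150 mM of starting material and elm's partner, φ of that starting material gives 42.6 mM, and oak's last reading, at 3.4 h, was 37.7 mM.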